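**Plan**
- Enabling feature: the only ring is a cyclopentanone with its ketone at C9, a CH2 at C10 and a β-hydroxyl at C11. It can therefore be closed at C9–C10 from a C9 aldehyde and a C10≡C11 alkyne, and the C10=C11 enone that results takes up the C11 oxygen afterwards.
- Retrosynthetic cuts, in order: C1 ester; C11–O; C10–Si; ring bond C9–C10 (alkyne hydroacylation); C7–C8 (α-chain alkylation); C11–C12 (conjugate alkynylation); C8=C12 (cross-metathesis); C13–C14 and C15–C16 (two epoxide openings).
- Forward: the C12–C20 chain is built from (S)-epichlorohydrin and extended to the enal; the alkyne goes onto C12 and the α-chain onto C8; the ring then closes in step 10, followed by C11 oxygenation and ester hydrolysis.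
- Stereochemistry: C15 from (S)-epichlorohydrin; C12 from the rhodium/(S)-DTBM-segphos alkynylation; C8 from the SAMP auxiliary (also the thermodynamically preferred trans arrangement in the ring); C11 by boryl addition anti to the C12 chain, oxidised with retention.

Key step: step 10

Remark: (S)-DTBM-segphos is assigned Re-face delivery at C12 by analogy with rhodium/(S)-binap-type conjugate additions; the antipodal ligand would be used if the sense proved opposite.

**Step 1**
Reactants: 1 (S)-epichlorohydrin; 2 n-butylmagnesium chloride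
Product: 4 (S)-1,2-epoxyheptane, via (S)-1-chloroheptan-2-ol 3 (not isolated)
Conditions: n-BuMgCl, CuI (5 mol%), THF, −40 °C; aq. NH4Cl; crude 3 then powdered NaOH, Et2O, rt
Reagents that add atoms: none
Why: Copper-catalysed Grignard opening of the epoxide at its CH2 terminus followed by Williamson-type closure of the chlorohydrin should give the epoxide, and since no bond to the stereocentre is touched the (S) centre (later C15) is carried over.

**Step 2**
Reactants: 4 (S)-1,2-epoxyheptane; 5 allylmagnesium chloride
Product: 6 (5S)-dec-1-en-5-ol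
Conditions: allylMgCl, CuI (10 mol%), THF, −30 → 0 °C
Reagents that add atoms: none
Why: Copper-catalysed Grignard opening of a terminal epoxide occurs at the unsubstituted carbon, so C13–C14 is formed with the carbinol centre untouched.

**Step 3**
Reactants: 6 (5S)-dec-1-en-5-ol
Product: 7 tert-butyl[(5S)-dec-1-en-5-yloxy]dimethylsilane
Conditions: TBSCl, imidazole, DMF, rt
Reagents that add atoms: tert-butyldimethylsilyl chloride, CC(C)(C)[Si](C)(C)Cl
Why: Standard silylation of a secondary alcohol; the ether prevents oxa-Michael closure onto the enal made next.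

**Step 4**
Reactants: 7 tert-butyl[(5S)-dec-1-en-5-yloxy]dimethylsilane; 8 (E)-but-2-enal (crotonaldehyde)
Product: 9 (2E,6S)-6-(tert-butyldimethylsilyloxy)undec-2-enal
Conditions: crotonaldehyde (5 equiv), second-generation Hoveyda–Grubbs catalyst (H2IMes)Cl2Ru(=CH-C6H4-2-O-i-Pr) (3 mol%), CH2Cl2, 40 °C
Reagents that add atoms: none
Why: Olefin cross-metathesis of an unhindered terminal alkene with crotonaldehyde should give the (E)-enal under thermodynamic control, with propene as the volatile co-product.

**Step 5**
Reactants: 9 (2E,6S)-6-(tert-butyldimethylsilyloxy)undec-2-enal; 10 (triisopropylsilyl)acetylene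
Product: 11 (3R,6S)-6-(tert-butyldimethylsilyloxy)-3-[(triisopropylsilyl)ethynyl]undecanal
Conditions: [Rh(OAc)(C2H4)2]2 (2.5 mol%), (S)-DTBM-segphos (6 mol%), alkyne (2 equiv), MeOH, 40 °C
Reagents that add atoms: none
Why: Rhodium-catalysed asymmetric conjugate alkynylation of an enal, in which the bulky silyl group and bulky bisphosphine suppress alkyne dimerisation; the alkynyl of the monovalent rhodium species is delivered to the Re face of C12 under ligand control, setting C12 as R.

**Step 6**
Reactants: 11 (3R,6S)-6-(tert-butyldimethylsilyloxy)-3-[(triisopropylsilyl)ethynyl]undecanal; 12 SAMP, (2S)-2-(methoxymethyl)pyrrolidin-1-amine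
Product: 13 SAMP hydrazone of 11
Conditions: SAMP (1.1 equiv), MgSO4, CH2Cl2, 0 °C → rt
Reagents that add atoms: none
Why: Hydrazone condensation masks the aldehyde against the fluoride and amide bases that follow and installs the auxiliary that will control C8.

**Step 7**
Reactants: 13 SAMP hydrazone of 11
Product: 14 SAMP hydrazone of (3R,6S)-6-(tert-butyldimethylsilyloxy)-3-ethynylundecanal
Conditions: Bu4NF (TBAF, 1.05 equiv), THF, −20 → 0 °C; aq. NH4Cl
Reagents that add atoms: none
Why: Fluoride desilylation of an alkynylsilane, where the C(sp)–Si bond (acetylide as leaving group) should cleave well before the secondary alkyl silyl ether at low temperature; this removes the bulky cap that step 5 needed but step 10 would not tolerate.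

**Step 8**
Reactants: 14 SAMP hydrazone of (3R,6S)-6-(tert-butyldimethylsilyloxy)-3-ethynylundecanal; 15 methyl 7-iodoheptanoate
Product: 17 SAMP hydrazone of methyl (8R,9R,12S)-12-(tert-butyldimethylsilyloxy)-8-formyl-9-[(trimethylsilyl)ethynyl]heptadecanoate, via C-silylated hydrazone 16 (not isolated)
Conditions: LiN(i-Pr)2 (LDA, 1.05 equiv), THF, −78 °C; TMSCl (1.05 equiv), −78 → 0 °C; LDA (1.2 equiv), 0 °C; 15 (1.2 equiv), −100 → −20 °C
Reagents that add atoms: chlorotrimethylsilane, C[Si](C)(C)Cl
Why: The acetylenic C–H is removed first and capped with silicon, after which SAMP-hydrazone (Enders) alkylation of the chelated lithium azaenolate with the primary iodide, whose ester is tolerated at low temperature, forms C7–C8 on the face dictated by the auxiliary and sets C8 as R.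

**Step 9**
Reactants: 17 SAMP hydrazone of the C8-alkylated aldehyde
Product: 18 methyl (8R,9R,12S)-12-(tert-butyldimethylsilyloxy)-8-formyl-9-[(trimethylsilyl)ethynyl]heptadecanoate
Conditions: O3, CH2Cl2, −78 °C, to the end point only; Ar purge
Reagents that add atoms: ozone, [O-][O+]=O
Why: Ozonolytic cleavage of the electron-rich hydrazone C=N is far faster than attack on the silylalkyne and is non-epimerising, so the α-branched aldehyde should be released with C8 intact.

**Step 10**
Reactants: 18 methyl (8R,9R,12S)-12-(tert-butyldimethylsilyloxy)-8-formyl-9-[(trimethylsilyl)ethynyl]heptadecanoate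
Product: 19 methyl 7-[(1R,5R)-5-[(3S)-3-(tert-butyldimethylsilyloxy)octyl]-2-oxo-3-(trimethylsilyl)cyclopent-3-en-1-yl]heptanoate
Conditions: [Rh(dppe)]2(BF4)2 (5 mol%, from [Rh(nbd)(dppe)]BF4 and H2), acetone, rt → 40 °C, Ar
Reagents that add atoms: none
Why: Oxidative addition of the C9–H bond to cationic monovalent rhodium gives an acyl hydride of trivalent rhodium; the hydride goes to C11 with net trans addition, C10 binds rhodium in a six-membered acyl–vinyl rhodacycle, and reductive elimination forms C9–C10. The closest known reaction type is the [Rh(dppe)]+-catalysed cyclisation of 4-alkynals to cyclopent-2-enones, applied here to a 2,3-disubstituted, silyl-capped member of that class. The five-membered ring closes as a formal 5-endo-dig acylation (both alkyne carbons end up in the ring), which the trans hydrometalation makes geometrically possible. No stereocentre is created: C12 and C15 are spectators, and C8 should be retained because the medium is neutral and non-enolising, its trans relation to C12 being in any case the favoured one in the enone. The step needs hydroacylation to outrun decarbonylation and four-membered-ring formation; the chelating dppe on a cationic centre in weakly coordinating acetone addresses the first, and the trans pathway together with the silyl cap (no terminal C–H, hence no vinylidene or oligomer formation) addresses the second.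

**Step 11**
Reactants: 19 silyl enone
Product: 20 methyl 7-[(1R,5S)-5-[(3S)-3-hydroxyoctyl]-2-oxocyclopent-3-en-1-yl]heptanoate
Conditions: Bu4NF (TBAF, 3 equiv), AcOH (3 equiv), THF, 0 °C → rt
Reagents that add atoms: none
Why: Fluoride-induced protodesilylation of a 2-silyl cyclopent-2-enone is combined with silyl ether cleavage, and the acetic acid buffer should keep the medium near neutral so that the base-sensitive 4,5-disubstituted enone is not isomerised.

**Step 12**
Reactants: 20 enone
Product: 22 methyl 7-[(1R,2R,3R)-3-hydroxy-2-[(3S)-3-hydroxyoctyl]-5-oxocyclopentyl]heptanoate, via 11-boryl ketone 21 (not isolated)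
Conditions: B2pin2 (1.1 equiv), CuCl (5 mol%), NaOt-Bu (10 mol%), xantphos (5 mol%), MeOH (2 equiv), THF, rt; then NaBO3·4H2O, THF/H2O, 0 °C
Reagents that add atoms: bis(pinacolato)diboron, CC1(C)OB(OC1(C)C)B1OC(C)(C)C(C)(C)O1 (boron of 21); sodium perborate, [Na+].[O-]OB=O (C11 oxygen of 22)
Why: Copper-catalysed conjugate borylation of a cyclic enone followed by perborate oxidation of the C–B bond with retention; the boryl copper species should add to C11 on the face opposite the adjacent C12 chain, setting C11 as R (11α), and the cold, mildly basic oxidant is chosen to spare the β-hydroxy ketone.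

**Step 13**
Reactants: 22 methyl ester
Product: 23 13,14-dihydro-PGE1, 7-[(1R,2R,3R)-3-hydroxy-2-[(3S)-3-hydroxyoctyl]-5-oxocyclopentyl]heptanoic acid
Conditions: porcine liver esterase, pH 7.5 phosphate buffer, acetone (10%), 30 °C
Reagents that add atoms: water, O
Why: Enzymatic ester hydrolysis at neutral pH should free the acid without the dehydration or C8 epimerisation that chemical saponification of a β-hydroxy cyclopentanone would cause.

**Compound list**
1 | (S)-epichlorohydrin, (2S)-2-(chloromethyl)oxirane | ClC[C@@H]1CO1 | starting material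
2 | n-butylmagnesium chloride | CCCC[Mg]Cl | starting material
3 | (2S)-1-chloroheptan-2-ol, formed and used without isolation | ClC[C@@H](O)CCCCC | intermediate
4 | (S)-1,2-epoxyheptane, (2S)-2-pentyloxirane | CCCCC[C@H]1CO1 | intermediate
5 | allylmagnesium chloride | C=CC[Mg]Cl | starting material
6 | (5S)-dec-1-en-5-ol | C=CCC[C@@H](O)CCCCC | intermediate
7 | tert-butyl[(5S)-dec-1-en-5-yloxy]dimethylsilane | C=CCC[C@@H](O[Si](C)(C)C(C)(C)C)CCCCC | intermediate
8 | (E)-but-2-enal (crotonaldehyde) | C/C=C/C=O | starting material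
9 | (2E,6S)-6-(tert-butyldimethylsilyloxy)undec-2-enal | O=C/C=C/CC[C@@H](O[Si](C)(C)C(C)(C)C)CCCCC | intermediate
10 | (triisopropylsilyl)acetylene | C#C[Si](C(C)C)(C(C)C)C(C)C | starting material
11 | (3R,6S)-6-(tert-butyldimethylsilyloxy)-3-[(triisopropylsilyl)ethynyl]undecanal | O=CC[C@@H](CC[C@@H](O[Si](C)(C)C(C)(C)C)CCCCC)C#C[Si](C(C)C)(C(C)C)C(C)C | intermediate
12 | SAMP, (2S)-2-(methoxymethyl)pyrrolidin-1-amine | COC[C@@H]1CCCN1N | starting material
13 | (E)-SAMP hydrazone of 11 | COC[C@@H]1CCCN1/N=C/C[C@@H](CC[C@@H](O[Si](C)(C)C(C)(C)C)CCCCC)C#C[Si](C(C)C)(C(C)C)C(C)C | intermediate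
14 | (E)-SAMP hydrazone of (3R,6S)-6-(tert-butyldimethylsilyloxy)-3-ethynylundecanal | COC[C@@H]1CCCN1/N=C/C[C@@H](CC[C@@H](O[Si](C)(C)C(C)(C)C)CCCCC)C#C | intermediate
15 | methyl 7-iodoheptanoate | COC(=O)CCCCCCI | starting material
16 | (E)-SAMP hydrazone of (3R,6S)-6-(tert-butyldimethylsilyloxy)-3-[(trimethylsilyl)ethynyl]undecanal, formed and used without isolation | COC[C@@H]1CCCN1/N=C/C[C@@H](CC[C@@H](O[Si](C)(C)C(C)(C)C)CCCCC)C#C[Si](C)(C)C | intermediate
17 | (E)-SAMP hydrazone of 18, methyl (8R,9R,12S)-12-(tert-butyldimethylsilyloxy)-8-[{[(2S)-2-(methoxymethyl)pyrrolidin-1-yl]imino}methyl]-9-[(trimethylsilyl)ethynyl]heptadecanoate | COC[C@@H]1CCCN1/N=C/[C@H](CCCCCCC(=O)OC)[C@@H](CC[C@@H](O[Si](C)(C)C(C)(C)C)CCCCC)C#C[Si](C)(C)C | intermediate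
18 | methyl (8R,9R,12S)-12-(tert-butyldimethylsilyloxy)-8-formyl-9-[(trimethylsilyl)ethynyl]heptadecanoate | O=C[C@H](CCCCCCC(=O)OC)[C@@H](CC[C@@H](O[Si](C)(C)C(C)(C)C)CCCCC)C#C[Si](C)(C)C | intermediate
19 | methyl 7-[(1R,5R)-5-[(3S)-3-(tert-butyldimethylsilyloxy)octyl]-2-oxo-3-(trimethylsilyl)cyclopent-3-en-1-yl]heptanoate | O=C1C([Si](C)(C)C)=C[C@H](CC[C@@H](O[Si](C)(C)C(C)(C)C)CCCCC)[C@H]1CCCCCCC(=O)OC | intermediate
20 | methyl 7-[(1R,5S)-5-[(3S)-3-hydroxyoctyl]-2-oxocyclopent-3-en-1-yl]heptanoate | O=C1C=C[C@H](CC[C@@H](O)CCCCC)[C@H]1CCCCCCC(=O)OC | intermediate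
21 | methyl 7-[(1R,2S,3R)-2-[(3S)-3-hydroxyoctyl]-5-oxo-3-(4,4,5,5-tetramethyl-1,3,2-dioxaborolan-2-yl)cyclopentyl]heptanoate, formed and used without isolation | O=C1C[C@@H](B2OC(C)(C)C(C)(C)O2)[C@H](CC[C@@H](O)CCCCC)[C@H]1CCCCCCC(=O)OC | intermediate
22 | methyl 7-[(1R,2R,3R)-3-hydroxy-2-[(3S)-3-hydroxyoctyl]-5-oxocyclopentyl]heptanoate | O=C1C[C@@H](O)[C@H](CC[C@@H](O)CCCCC)[C@H]1CCCCCCC(=O)OC | intermediate
23 | 13,14-dihydro-PGE1, 7-[(1R,2R,3R)-3-hydroxy-2-[(3S)-3-hydroxyoctyl]-5-oxocyclopentyl]heptanoic acid | CCCCC[C@H](O)CC[C@H]1[C@H](O)CC(=O)[C@@H]1CCCCCCC(=O)O | target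

**Step count and risks**
Total: 13 steps. Longest linear sequence: 13 steps (1 → 23); the route is fully linear.

Steps most likely to fail:

1. Step 10. Decarbonylation of the acyl rhodium hydride, or stalled insertion of the hindered silyl-capped alkyne next to two branched carbons, may outpace ring closure. Fallback: setting out from 18, the same C9–C10 bond is made by a vinylsilane-terminated Friedel–Crafts acylation. Semihydrogenation of the silylalkyne (H2, Pd/CaCO3 poisoned with Pb(OAc)2, quinoline) should give methyl (8R,9R,12S)-12-(tert-butyldimethylsilyloxy)-8-formyl-9-[(Z)-2-(trimethylsilyl)ethenyl]heptadecanoate F1. Pinnick oxidation (NaClO2, NaH2PO4, 2-methylbut-2-ene) gives the corresponding C9 carboxylic acid F2. Oxalyl chloride converts it into the acid chloride F3, which SnCl4 (CH2Cl2, −78 °C) should cyclise by ipso attack at C10, with loss of the silyl group, to the 15-O-silyl enone F4. HF·pyridine then removes the silyl ether and the route is rejoined at 20.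

2. Step 11. Under fluoride the C10=C11 double bond may migrate towards the tetrasubstituted C8–C12 position, or C–Si cleavage may lag behind silyl ether cleavage. Fallback: setting out from 19, silicon is removed only after the conjugate addition. Copper-catalysed boryl addition (B2pin2, CuCl, NaOt-Bu, xantphos, MeOH, THF) on the silyl enone itself should give the 10-silyl 11-boryl ketone F5. K2CO3 in MeOH cleaves the C–Si bond of this α-silyl ketone to the 11-boryl ketone F6. NaBO3·4H2O gives the 15-O-silyl 11-alcohol F7, and HF·pyridine in MeCN rejoins the route at 22.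

3. Step 12. Facial discrimination in the boryl transfer may be insufficient, or the β-hydroxy ketone may dehydrate during the basic oxidation. Fallback: setting out from 20, Weitz–Scheffer epoxidation (H2O2, catalytic NaOH, MeOH, −30 °C) anti to the C12 chain should give the 10α,11α-epoxy ketone F8. Reductive opening at C10 with the phenylselenide–borane reagent from (PhSe)2 and NaBH4 (AcOH, EtOH, 0 °C) then gives the 11α-alcohol and rejoins the route at 22.

**Further compounds**
F1 | step 10 | methyl (8R,9R,12S)-12-(tert-butyldimethylsilyloxy)-8-formyl-9-[(Z)-2-(trimethylsilyl)ethenyl]heptadecanoate | O=C[C@H](CCCCCCC(=O)OC)[C@@H](CC[C@@H](O[Si](C)(C)C(C)(C)C)CCCCC)/C=C\[Si](C)(C)C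
F2 | step 10 | C9 carboxylic acid from F1 (formyl oxidised to CO2H, configuration unchanged) | OC(=O)[C@H](CCCCCCC(=O)OC)[C@@H](CC[C@@H](O[Si](C)(C)C(C)(C)C)CCCCC)/C=C\[Si](C)(C)C
F3 | step 10 | acid chloride of F2 | ClC(=O)[C@H](CCCCCCC(=O)OC)[C@@H](CC[C@@H](O[Si](C)(C)C(C)(C)C)CCCCC)/C=C\[Si](C)(C)C
F4 | step 10 | 15-O-tert-butyldimethylsilyl ether of 20 | O=C1C=C[C@H](CC[C@@H](O[Si](C)(C)C(C)(C)C)CCCCC)[C@H]1CCCCCCC(=O)OC
F5 | step 11 | 10-(trimethylsilyl)-11α-(pinacolboryl) ketone with 15-O-silyl ether (C10 epimers) | O=C1C([Si](C)(C)C)[C@@H](B2OC(C)(C)C(C)(C)O2)[C@H](CC[C@@H](O[Si](C)(C)C(C)(C)C)CCCCC)[C@H]1CCCCCCC(=O)OC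
F6 | step 11 | 15-O-tert-butyldimethylsilyl ether of 21 | O=C1C[C@@H](B2OC(C)(C)C(C)(C)O2)[C@H](CC[C@@H](O[Si](C)(C)C(C)(C)C)CCCCC)[C@H]1CCCCCCC(=O)OC
F7 | step 11 | 15-O-tert-butyldimethylsilyl ether of 22 | O=C1C[C@@H](O)[C@H](CC[C@@H](O[Si](C)(C)C(C)(C)C)CCCCC)[C@H]1CCCCCCC(=O)OC
F8 | step 12 | 10α,11α-epoxide of 20 | O=C1[C@H]2O[C@H]2[C@H](CC[C@@H](O)CCCCC)[C@H]1CCCCCCC(=O)OC
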